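**Retrosynthetic overview**

1. The only ring, the 35-membered lactone, is closed last at the acyl–O bond. As a thioesterase does with an ω-hydroxy acyl chain, a serine hydrolase (immobilised lipase) cyclises unprotected methyl 34-hydroxytetratriacontanoate directly, with no saponification and no activating agent.
2. The C34 seco ester is split into C22 + C12: sp3–sp3 Suzuki coupling of the 9-BBN adduct of methyl docos-21-enoate with 12-bromododecan-1-ol (free OH).
3. Methyl docos-21-enoate is split into C11 + C11: Cu-catalysed coupling of undec-10-enylmagnesium bromide with methyl 11-bromoundecanoate.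
4. Order: chain first (two C–C couplings), ring last; no protecting groups.

Assumption: the target is read as the lactone of 34-hydroxytetratriacontanoic acid (33 CH2 groups, 35-membered ring, C34H66O2); it has no stereocentre, so it is one achiral compound and no enantiocontrol is needed.

**Route**

Step 1
Reactants: 1 11-bromoundec-1-ene; 2 magnesium; 3 methyl 11-bromoundecanoate
Product: 5 methyl docos-21-enoate, via undec-10-enylmagnesium bromide 4 (not isolated)
Conditions: 1 (1.2 equiv), Mg (1.3 equiv), THF, 40 °C; then added over 1 h to 3 (1.0 equiv), Li2CuCl4 (3 mol%), NMP (4 equiv), THF, 0 °C → rt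
Reagents that add atoms: none
Why: Copper-catalysed sp3–sp3 Grignard coupling (Kochi–Cahiez type), in which the alkylcopper species displaces the primary bromide of 3 much faster than the slowly added Grignard reagent attacks the methyl ester in the presence of NMP; the terminal alkene is inert and no stereocentre is formed.

Step 2
Reactants: 5 methyl docos-21-enoate; 6 9-borabicyclo[3.3.1]nonane (9-BBN); 7 12-bromododecan-1-ol
Product: 9 methyl 34-hydroxytetratriacontanoate, via B-alkyl-9-BBN adduct 8 (not isolated)
Conditions: 9-BBN (1.1 equiv, 0.5 M in THF), THF, 0 °C → rt, 6 h; then 7 (0.9 equiv), Pd(OAc)2 (4 mol%), PCy3 (8 mol%), K3PO4·H2O (1.2 equiv), THF, rt, 24 h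
Reagents that add atoms: none
Why: Anti-Markovnikov hydroboration of the terminal alkene with 9-BBN (the ester is not reduced at rt) followed by Fu-type alkyl–alkyl Suzuki–Miyaura coupling, where Pd/PCy3 inserts into the primary C–Br bond and reductive elimination outruns β-hydride elimination, while the mild hydrated phosphate base leaves the methyl ester and the free primary OH untouched; no stereocentre is formed.

Step 3
Reactants: 9 methyl 34-hydroxytetratriacontanoate
Product: 10 oxacyclopentatriacontan-2-one (tetratriacontan-34-olide)
Conditions: Novozym 435 (immobilised Candida antarctica lipase B), 5 Å MS, toluene, 1 mM, 70 °C, 72 h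
Reagents that add atoms: none
Why: Lipase-catalysed transesterification macrolactonisation, in which the active-site serine is acylated by the methyl ester to give the same acyl-O-serine intermediate a thioesterase uses and the chain's own 34-OH then releases the lactone; because the enzyme also re-opens linear and cyclic oligoesters, the mixture equilibrates at 1 mM towards the entropically favoured strain-free monomeric ring while the sieves take up methanol, and no stereocentre is formed.

**Compound list**

1 | 11-bromoundec-1-ene | C=CCCCCCCCCCBr | starting material
2 | magnesium (turnings) | [Mg] | starting material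
3 | methyl 11-bromoundecanoate | COC(=O)CCCCCCCCCCBr | starting material
4 | undec-10-enylmagnesium bromide | C=CCCCCCCCCC[Mg]Br | intermediate
5 | methyl docos-21-enoate | COC(=O)CCCCCCCCCCCCCCCCCCCC=C | intermediate
6 | 9-borabicyclo[3.3.1]nonane (9-BBN, written as monomer) | B1C2CCCC1CCC2 | starting material
7 | 12-bromododecan-1-ol | OCCCCCCCCCCCCBr | starting material
8 | methyl 22-(9-borabicyclo[3.3.1]nonan-9-yl)docosanoate | COC(=O)CCCCCCCCCCCCCCCCCCCCCB1C2CCCC1CCC2 | intermediate
9 | methyl 34-hydroxytetratriacontanoate | COC(=O)CCCCCCCCCCCCCCCCCCCCCCCCCCCCCCCCCO | intermediate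
10 | oxacyclopentatriacontan-2-one (tetratriacontan-34-olide; achiral) | O=C1CCCCCCCCCCCCCCCCCCCCCCCCCCCCCCCCCO1 | target

**Step count and risks**

Total step count: 3. Longest linear sequence: 3.

The steps most likely to fail, most risky first:

Step 3. The enzyme may not turn over a C34 acyl chain, or the product may stay at linear or cyclic oligoesters; a 35-membered monolactone is larger than those usually made this way, although the same enzyme forms cyclic oligolactones of this ring size in dilute solution. The fallback sets out from 9 and comes back at 10. Compound 9 is saponified (LiOH, THF/MeOH/H2O, 60 °C, then acid) to 34-hydroxytetratriacontanoic acid F1. This is converted with 2,2'-dipyridyl disulfide and PPh3 in warm toluene into S-pyridin-2-yl 34-hydroxytetratriacontanethioate F2. The thioester is added slowly to refluxing xylene (final 0.5 mM, AgOTf optional), so that a Corey–Nicolaou double-activation macrolactonisation gives 10.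

Step 2. The alkyl–Pd species from 7 may undergo β-hydride elimination or reduction, and the free OH may slow transmetalation. The fallback sets out from 5 and comes back at 9. Radical anti-Markovnikov hydrobromination of 5 (HBr gas, dibenzoyl peroxide, hexane, 0 °C) gives methyl 22-bromodocosanoate F3. In parallel, 7 is protected with 3,4-dihydro-2H-pyran and PPTS as 2-[(12-bromododecyl)oxy]oxane F4, which is converted with Mg in THF into [12-(oxan-2-yloxy)dodecyl]magnesium bromide F5. F5 is coupled with F3 under the Li2CuCl4/NMP conditions of step 1 to give methyl 34-(oxan-2-yloxy)tetratriacontanoate F6. PPTS in MeOH/THF at 50 °C then removes the THP group and returns 9.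

Step 1. The Grignard reagent may add to the ester of 3, or Wurtz homocoupling to docosa-1,21-diene may erode the yield. The fallback sets out from 1 and comes back at 5. Commercial methyl undec-10-enoate (C=CCCCCCCCCC(=O)OC) is hydroborated with 6 in THF to methyl 11-(9-borabicyclo[3.3.1]nonan-9-yl)undecanoate F7. F7 is coupled with 1 under Pd(OAc)2/PCy3 and K3PO4·H2O in THF at rt (B-alkyl Suzuki coupling) to give 5, so no Grignard reagent ever meets the ester.

**Further compounds**

F1 | step 3 | 34-hydroxytetratriacontanoic acid | OC(=O)CCCCCCCCCCCCCCCCCCCCCCCCCCCCCCCCCO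
F2 | step 3 | S-pyridin-2-yl 34-hydroxytetratriacontanethioate | O=C(Sc1ccccn1)CCCCCCCCCCCCCCCCCCCCCCCCCCCCCCCCCO
F3 | step 2 | methyl 22-bromodocosanoate | COC(=O)CCCCCCCCCCCCCCCCCCCCCBr
F4 | step 2 | 2-[(12-bromododecyl)oxy]oxane (racemic) | BrCCCCCCCCCCCCOC1CCCCO1
F5 | step 2 | [12-(oxan-2-yloxy)dodecyl]magnesium bromide (racemic) | Br[Mg]CCCCCCCCCCCCOC1CCCCO1
F6 | step 2 | methyl 34-(oxan-2-yloxy)tetratriacontanoate (racemic) | COC(=O)CCCCCCCCCCCCCCCCCCCCCCCCCCCCCCCCCOC1CCCCO1
F7 | step 1 | methyl 11-(9-borabicyclo[3.3.1]nonan-9-yl)undecanoate | COC(=O)CCCCCCCCCCB1C2CCCC1CCC2
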